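Everything rests on opening ring A across its C1–C2 bond. A benzoic acid with hydroxyls at C4 and C6, the oxoheptyl chain at C2 and the ring B oxygen at C3 is the aromatized form of a 3,5,7-triketo ester whose chain carbon 6 already carries that oxygen. The key step frees this ester from a dioxinone with benzyl alcohol and then, with carbonate base, closes ring A by aldol attack of the ester-flanked methylene (future C1) on the ketone that becomes C2, followed by loss of water. The precursor is a 6-substituted dioxinone bearing a racemic 2-aryloxy-1,3-diketone, with the isocoumarin ether on an sp3 carbon and the side-chain ketone masked as a dioxolane.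

Key step: step 11

Remark on the chemistry: the target has no stereocentre; the aryloxy methine of the key-step precursor is racemic and largely enolized and the centres of the aldol adduct are transient, so no configuration is assigned to any compound.

Step 1
Reactants: 1 methyl orsellinate (methyl 2,4-dihydroxy-6-methylbenzoate)
Product: 2 methyl 2,4-dimethoxy-6-methylbenzoate
Conditions: MeI (3 equiv), K2CO3 (3 equiv), acetone, reflux
Reagents that add atoms: iodomethane, CI
Why: Williamson ether synthesis: K2CO3 deprotonates both phenols and excess MeI at reflux should methylate even the hydrogen-bonded 2-hydroxyl, which removes the acidic protons that would quench the benzylic lithiation of step 2.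

Step 2
Reactants: 2 methyl 2,4-dimethoxy-6-methylbenzoate; 3 hexanoyl chloride
Product: 5 methyl 2,4-dimethoxy-6-(2-oxoheptyl)benzoate, via lithiated toluate 4 (not isolated)
Conditions: 2 (2.0 equiv), LiN(iPr)2 (2.0 equiv), THF, −78 °C; then 3 (1.0 equiv), −78 °C; aq NH4Cl
Reagents that add atoms: none
Why: Lateral lithiation of the ortho-toluate gives an ester-stabilized benzylic anion that should be C-acylated by the acid chloride at −78 °C, the second equivalent of anion deprotonating the more acidic benzyl ketone so that over-addition is blocked and that equivalent of 2 is recovered.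

Step 3
Reactants: 5 methyl 2,4-dimethoxy-6-(2-oxoheptyl)benzoate
Product: 6 6,8-dimethoxy-3-pentyl-1H-isochromen-1-one
Conditions: p-TsOH·H2O (0.1 equiv), PhMe, reflux, 4 Å MS
Reagents that add atoms: none
Why: Acid-catalysed enol lactonization, a 6-exo-trig attack of the ketone enol oxygen on the ortho ester with loss of methanol, should be driven by removal of methanol and by the conjugation gained in the isocoumarin.

Step 4
Reactants: 6 6,8-dimethoxy-3-pentyl-1H-isochromen-1-one
Product: 7 8-hydroxy-6-methoxy-3-pentyl-1H-isochromen-1-one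
Conditions: BCl3 (1.2 equiv), CH2Cl2, −78 to 0 °C; H2O
Reagents that add atoms: none
Why: Chelation-directed ether cleavage: BCl3 bound to the lactone carbonyl should form a six-membered chelate with the peri 8-methoxy oxygen and lose chloromethane from that group only, so the 6-methoxy group stays.

Step 5
Reactants: 8 ethyl 3-oxooctanoate
Product: 9 ethyl 2-(2-pentyl-1,3-dioxolan-2-yl)acetate
Conditions: HOCH2CH2OH (3 equiv), p-TsOH·H2O (0.05 equiv), PhMe, reflux, Dean–Stark
Reagents that add atoms: ethylene glycol, OCCO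
Why: Acid-catalysed ketalization with azeotropic removal of water should protect the ketone of the beta-keto ester as its dioxolane, the mask that later keeps this carbonyl and its alpha-methylene out of the aldol chemistry.

Step 6
Reactants: 9 ethyl 2-(2-pentyl-1,3-dioxolan-2-yl)acetate
Product: 10 N-methoxy-N-methyl-2-(2-pentyl-1,3-dioxolan-2-yl)acetamide
Conditions: MeNH(OMe)·HCl (1.5 equiv), iPrMgCl (3.0 equiv), THF, −20 °C; aq NH4Cl
Reagents that add atoms: N,O-dimethylhydroxylamine hydrochloride, CNOC.Cl
Why: The chloromagnesium amide formed from MeNH(OMe)·HCl and iPrMgCl should convert the ethyl ester directly into the N-methoxy-N-methylamide by acyl substitution, the ketal being stable to the basic magnesium reagent at low temperature.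

Step 7
Reactants: 11 2,2,6-trimethyl-4H-1,3-dioxin-4-one; 12 acetyl chloride
Product: 14 2,2-dimethyl-6-(2-oxopropyl)-4H-1,3-dioxin-4-one, via lithium dienolate 13 (not isolated)
Conditions: 11 (2.0 equiv), LiN(SiMe3)2 (2.0 equiv), THF, −78 °C; then 12 (1.0 equiv), −78 °C; aq NH4Cl
Reagents that add atoms: none
Why: Gamma-deprotonation of 11 gives the cross-conjugated lithium dienolate 13, which should be C-acylated at its exocyclic carbon by acetyl chloride (vinylogous Claisen-type acylation), the second equivalent of 13 taking up the acidic proton of the product.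

Step 8
Reactants: 14 2,2-dimethyl-6-(2-oxopropyl)-4H-1,3-dioxin-4-one; 10 N-methoxy-N-methyl-2-(2-pentyl-1,3-dioxolan-2-yl)acetamide
Product: 16 6-[2,4-dioxo-5-(2-pentyl-1,3-dioxolan-2-yl)pentyl]-2,2-dimethyl-4H-1,3-dioxin-4-one, via dilithium dianion 15 (not isolated)
Conditions: LiN(iPr)2 (2.1 equiv), THF, −78 °C; then 10 (1.0 equiv), −78 to −30 °C; aq NH4Cl at −78 °C
Reagents that add atoms: none
Why: Crossed Claisen condensation in the Weinreb ketone synthesis mode: dianion 15 should attack the amide through its more basic terminal carbon, and the chelated tetrahedral adduct collapses only on quench, which gives the enolized 1,3-diketone without over-addition.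

Step 9
Reactants: 16 6-[2,4-dioxo-5-(2-pentyl-1,3-dioxolan-2-yl)pentyl]-2,2-dimethyl-4H-1,3-dioxin-4-one
Product: 17 6-[3-diazo-2,4-dioxo-5-(2-pentyl-1,3-dioxolan-2-yl)pentyl]-2,2-dimethyl-4H-1,3-dioxin-4-one
Conditions: 4-AcNHC6H4SO2N3 (1.05 equiv), Et3N (1.1 equiv), MeCN, 0 °C, 30 min
Reagents that add atoms: 4-acetamidobenzenesulfonyl azide, CC(=O)Nc1ccc(cc1)S(=O)(=O)N=[N+]=[N-]
Why: Regitz diazo transfer should take place at the most acidic carbon, the methylene between the two ketones, and it is fast enough at 0 °C that the amine base has no time to cyclize the dioxinone onto the diketone.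

Step 10
Reactants: 17 6-[3-diazo-2,4-dioxo-5-(2-pentyl-1,3-dioxolan-2-yl)pentyl]-2,2-dimethyl-4H-1,3-dioxin-4-one; 7 8-hydroxy-6-methoxy-3-pentyl-1H-isochromen-1-one
Product: 18 6-{3-[(6-methoxy-1-oxo-3-pentyl-1H-isochromen-8-yl)oxy]-2,4-dioxo-5-(2-pentyl-1,3-dioxolan-2-yl)pentyl}-2,2-dimethyl-4H-1,3-dioxin-4-one
Conditions: Rh2(OAc)4 (2 mol %), ClCH2CH2Cl, 60 °C, slow addition of 17 (2.5 equiv) to 7 (1.0 equiv, 1 M)
Reagents that add atoms: none
Why: Rhodium-carbenoid O–H insertion: the phenol oxygen should add to the electrophilic diacyl carbenoid and a 1,2-proton shift then gives the hindered aryl ether at an sp3 carbon under neutral conditions, with slow addition of excess 17 to concentrated 7 favouring bimolecular insertion over carbene dimerization and over capture by the dioxolane oxygen.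

Step 11
Reactants: 18 6-{3-[(6-methoxy-1-oxo-3-pentyl-1H-isochromen-8-yl)oxy]-2,4-dioxo-5-(2-pentyl-1,3-dioxolan-2-yl)pentyl}-2,2-dimethyl-4H-1,3-dioxin-4-one; 19 benzyl alcohol
Product: 23 benzyl 4,6-dihydroxy-3-[(6-methoxy-1-oxo-3-pentyl-1H-isochromen-8-yl)oxy]-2-[(2-pentyl-1,3-dioxolan-2-yl)methyl]benzoate, via acylketene 20 (not isolated), via benzyl triketo ester 21 (not isolated), via cyclic aldol adduct 22 (not isolated)
Conditions: 19 (3 equiv), PhMe (0.05 M), 110 °C; then Cs2CO3 (3 equiv), iPrOH–CH2Cl2, 20 °C; then AcOH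
Reagents that add atoms: none
Why: Thermal retro-[4+2] cleavage of the dioxinone expels acetone and gives acylketene 20, which benzyl alcohol captures as the enolized triketo ester 21; Cs2CO3 then lets the ester-flanked methylene add to the chain ketone next to the aryloxy carbon to give 22, and loss of water with enolization of the two remaining ring ketones delivers the resorcylate. The closest known reaction type is the dioxinone-based biomimetic resorcylate synthesis (acylketene capture by an alcohol, then aldol aromatization of a 3,5,7-triketo ester), here extended to a chain that carries an aryloxy group. Ring A closes by a 6-exo-trig aldol addition of the enolate carbon to an exocyclic C=O. No stereocentre persists, because the racemic aryloxy methine and the centres of 22 all become sp2 carbons of the arene. The step needs regioselective C1–C2 closure, and the substrate secures it because the ester-flanked methylene is the only doubly activated carbon that can reach a ketone through a six-membered ring: the methylene between the two ketones has no carbonyl within such reach, the more acidic aryloxy methine could only close by Claisen attack on the ester to a quaternary adduct that cannot aromatize and so reverts, and the dioxolane leaves the far methylene singly activated and removes the fourth carbonyl. Carbonate in a poorly nucleophilic alcohol should keep the ring B lactone closed and the diketonate-stabilized aryloxy carbanion too unreactive to add to it, and the AcOH finish spares the dioxolane.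

Step 12
Reactants: 23 benzyl 4,6-dihydroxy-3-[(6-methoxy-1-oxo-3-pentyl-1H-isochromen-8-yl)oxy]-2-[(2-pentyl-1,3-dioxolan-2-yl)methyl]benzoate
Product: 24 benzyl 4,6-dihydroxy-3-[(6-methoxy-1-oxo-3-pentyl-1H-isochromen-8-yl)oxy]-2-(2-oxoheptyl)benzoate
Conditions: 1 M aq HCl, THF, 20 °C
Reagents that add atoms: water, O
Why: Acid-catalysed hydrolysis of the dioxolane should release the ketone while the carboxyl group is still blocked as the benzyl ester, so no lactol or enol lactone can form, and dilute acid at room temperature leaves the benzyl ester, the isocoumarin lactone and the diaryl ether alone.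

Step 13
Reactants: 24 benzyl 4,6-dihydroxy-3-[(6-methoxy-1-oxo-3-pentyl-1H-isochromen-8-yl)oxy]-2-(2-oxoheptyl)benzoate
Product: 25 beta-collatolic acid (4,6-dihydroxy-3-[(6-methoxy-1-oxo-3-pentyl-1H-isochromen-8-yl)oxy]-2-(2-oxoheptyl)benzoic acid)
Conditions: H2 (1 atm), 10% Pd on carbon, EtOAc, 20 °C, stopped after 1 equiv of H2
Reagents that add atoms: none
Why: Hydrogenolysis of the benzylic C–O bond on palladium should free the acid under neutral conditions and is much faster than saturation of the isocoumarin C3–C4 double bond, so hydrogen uptake is stopped at one equivalent, and the aliphatic ketone is inert.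

Compound list
1 | methyl orsellinate (methyl 2,4-dihydroxy-6-methylbenzoate) | COC(=O)c1c(C)cc(O)cc1O | starting material
2 | methyl 2,4-dimethoxy-6-methylbenzoate | COC(=O)c1c(C)cc(OC)cc1OC | intermediate
3 | hexanoyl chloride | CCCCCC(Cl)=O | starting material
4 | lithiated toluate (methyl 2-(lithiomethyl)-4,6-dimethoxybenzoate) | COC(=O)c1c(C[Li])cc(OC)cc1OC | intermediate (not isolated)
5 | methyl 2,4-dimethoxy-6-(2-oxoheptyl)benzoate | CCCCCC(=O)Cc1cc(OC)cc(OC)c1C(=O)OC | intermediate
6 | 6,8-dimethoxy-3-pentyl-1H-isochromen-1-one | CCCCCc1cc2cc(OC)cc(OC)c2c(=O)o1 | intermediate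
7 | 8-hydroxy-6-methoxy-3-pentyl-1H-isochromen-1-one | CCCCCc1cc2cc(OC)cc(O)c2c(=O)o1 | intermediate
8 | ethyl 3-oxooctanoate | CCCCCC(=O)CC(=O)OCC | starting material
9 | ethyl 2-(2-pentyl-1,3-dioxolan-2-yl)acetate | CCCCCC1(CC(=O)OCC)OCCO1 | intermediate
10 | N-methoxy-N-methyl-2-(2-pentyl-1,3-dioxolan-2-yl)acetamide | CCCCCC1(CC(=O)N(C)OC)OCCO1 | intermediate
11 | 2,2,6-trimethyl-4H-1,3-dioxin-4-one | CC1=CC(=O)OC(C)(C)O1 | starting material
12 | acetyl chloride | CC(Cl)=O | starting material
13 | lithium dienolate of 11 (4-lithiooxy-2,2-dimethyl-6-methylidene-1,3-dioxine) | C=C1C=C(O[Li])OC(C)(C)O1 | intermediate (not isolated)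
14 | 2,2-dimethyl-6-(2-oxopropyl)-4H-1,3-dioxin-4-one | CC(=O)CC1=CC(=O)OC(C)(C)O1 | intermediate
15 | dilithium dianion of 14 | C=C(O[Li])C=C1C=C(O[Li])OC(C)(C)O1 | intermediate (not isolated)
16 | 6-[2,4-dioxo-5-(2-pentyl-1,3-dioxolan-2-yl)pentyl]-2,2-dimethyl-4H-1,3-dioxin-4-one | CC1(C)OC(=O)C=C(CC(=O)CC(=O)CC2(CCCCC)OCCO2)O1 | intermediate
17 | 6-[3-diazo-2,4-dioxo-5-(2-pentyl-1,3-dioxolan-2-yl)pentyl]-2,2-dimethyl-4H-1,3-dioxin-4-one | CC1(C)OC(=O)C=C(CC(=O)C(=[N+]=[N-])C(=O)CC2(CCCCC)OCCO2)O1 | intermediate
18 | 6-{3-[(6-methoxy-1-oxo-3-pentyl-1H-isochromen-8-yl)oxy]-2,4-dioxo-5-(2-pentyl-1,3-dioxolan-2-yl)pentyl}-2,2-dimethyl-4H-1,3-dioxin-4-one (racemic, largely enolized; key-step precursor) | CC1(C)OC(=O)C=C(CC(=O)C(Oc2cc(OC)cc3cc(CCCCC)oc(=O)c23)C(=O)CC2(CCCCC)OCCO2)O1 | intermediate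
19 | benzyl alcohol | OCc1ccccc1 | starting material
20 | acylketene (6-[(6-methoxy-1-oxo-3-pentyl-1H-isochromen-8-yl)oxy]-8-(2-pentyl-1,3-dioxolan-2-yl)oct-1-ene-1,3,5,7-tetrone) | O=C=CC(=O)CC(=O)C(Oc1cc(OC)cc2cc(CCCCC)oc(=O)c12)C(=O)CC1(CCCCC)OCCO1 | intermediate (not isolated)
21 | benzyl triketo ester (benzyl 6-[(6-methoxy-1-oxo-3-pentyl-1H-isochromen-8-yl)oxy]-3,5,7-trioxo-8-(2-pentyl-1,3-dioxolan-2-yl)octanoate) | O=C(CC(=O)CC(=O)C(Oc1cc(OC)cc2cc(CCCCC)oc(=O)c12)C(=O)CC1(CCCCC)OCCO1)OCc1ccccc1 | intermediate (not isolated)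
22 | cyclic aldol adduct (benzyl 2-hydroxy-3-[(6-methoxy-1-oxo-3-pentyl-1H-isochromen-8-yl)oxy]-4,6-dioxo-2-[(2-pentyl-1,3-dioxolan-2-yl)methyl]cyclohexane-1-carboxylate, mixture of diastereomers) | O=C1CC(=O)C(Oc2cc(OC)cc3cc(CCCCC)oc(=O)c23)C(O)(CC2(CCCCC)OCCO2)C1C(=O)OCc1ccccc1 | intermediate (not isolated)
23 | benzyl 4,6-dihydroxy-3-[(6-methoxy-1-oxo-3-pentyl-1H-isochromen-8-yl)oxy]-2-[(2-pentyl-1,3-dioxolan-2-yl)methyl]benzoate (key-step product) | CCCCCC1(Cc2c(Oc3cc(OC)cc4cc(CCCCC)oc(=O)c34)c(O)cc(O)c2C(=O)OCc2ccccc2)OCCO1 | intermediate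
24 | benzyl 4,6-dihydroxy-3-[(6-methoxy-1-oxo-3-pentyl-1H-isochromen-8-yl)oxy]-2-(2-oxoheptyl)benzoate | CCCCCC(=O)Cc1c(Oc2cc(OC)cc3cc(CCCCC)oc(=O)c23)c(O)cc(O)c1C(=O)OCc1ccccc1 | intermediate
25 | beta-collatolic acid (4,6-dihydroxy-3-[(6-methoxy-1-oxo-3-pentyl-1H-isochromen-8-yl)oxy]-2-(2-oxoheptyl)benzoic acid) | CCCCCC(=O)Cc1c(Oc2cc(OC)cc3cc(CCCCC)oc(=O)c23)c(O)cc(O)c1C(=O)O | target

Total step count: 13.
Longest linear sequence: 8 steps (steps 1, 2, 3, 4, 10, 11, 12, 13; the branch through steps 5, 6, 8, 9 is equally long).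

Steps most likely to fail

Step 10. What may go wrong: the carbenoid is intercepted within the molecule by a dioxolane oxygen five atoms away (oxonium ylide formation and rearrangement), or it dimerizes, faster than the hindered, hydrogen-bonded phenol inserts. The fallback makes the ether first by Williamson alkylation and then builds the chain by two Claisen acylations, with no carbenoid. Setting out from 7, alkylation with tert-butyl bromoacetate (K2CO3, DMF) should give tert-butyl 2-[(6-methoxy-1-oxo-3-pentyl-1H-isochromen-8-yl)oxy]acetate F1. CF3CO2H in CH2Cl2 cleaves the ester to 2-[(6-methoxy-1-oxo-3-pentyl-1H-isochromen-8-yl)oxy]acetic acid F2, and (COCl)2 with catalytic DMF gives 2-[(6-methoxy-1-oxo-3-pentyl-1H-isochromen-8-yl)oxy]acetyl chloride F3. Acylation of dienolate 13 (from 11) at −78 °C gives 6-{3-[(6-methoxy-1-oxo-3-pentyl-1H-isochromen-8-yl)oxy]-2-oxopropyl}-2,2-dimethyl-4H-1,3-dioxin-4-one F4. A second enolization with LiN(iPr)2 (2 equiv) and acylation by amide 10, both kept at or below −40 °C so that the aryloxy carbanion does not add to the ring B lactone, then rejoins the route at 18.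

Step 11. What may go wrong: the acylketene is captured internally by an enol oxygen (pyranone formation) before benzyl alcohol reaches it, or the carbonate stage stalls at the aldol adduct or opens the isocoumarin lactone. The fallback aromatizes before the dioxinone is opened. Setting out from 18, Et3N in CH2Cl2 at 20 °C should let the alpha-carbon of the intact dioxinone add to the same ketone and aromatize. This forms the same C1–C2 bond and gives the acetonide-protected resorcylate 7-hydroxy-6-[(6-methoxy-1-oxo-3-pentyl-1H-isochromen-8-yl)oxy]-2,2-dimethyl-5-[(2-pentyl-1,3-dioxolan-2-yl)methyl]-4H-1,3-benzodioxin-4-one F5. Warming F5 with benzyl alcohol 19 and K2CO3 in THF opens the acetonide ester by transesterification and rejoins the route at 23.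

Step 8. What may go wrong: proton transfer from the alpha-methylene of the amide to the dianion, followed by beta-elimination that opens the dioxolane, or O-acylation, takes the place of C-acylation. The fallback replaces the Claisen acylation with aldol addition and oxidation. Setting out from 9, iBu2AlH in CH2Cl2 at −78 °C should give 2-(2-pentyl-1,3-dioxolan-2-yl)acetaldehyde F6. Its addition to dianion 15 (from 14) at −78 °C gives 6-[4-hydroxy-2-oxo-5-(2-pentyl-1,3-dioxolan-2-yl)pentyl]-2,2-dimethyl-4H-1,3-dioxin-4-one F7, and oxidation with Dess–Martin periodinane rejoins the route at 16.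

Further compounds
F1 | step 10 | tert-butyl 2-[(6-methoxy-1-oxo-3-pentyl-1H-isochromen-8-yl)oxy]acetate | CCCCCc1cc2cc(OC)cc(OCC(=O)OC(C)(C)C)c2c(=O)o1
F2 | step 10 | 2-[(6-methoxy-1-oxo-3-pentyl-1H-isochromen-8-yl)oxy]acetic acid | CCCCCc1cc2cc(OC)cc(OCC(=O)O)c2c(=O)o1
F3 | step 10 | 2-[(6-methoxy-1-oxo-3-pentyl-1H-isochromen-8-yl)oxy]acetyl chloride | CCCCCc1cc2cc(OC)cc(OCC(Cl)=O)c2c(=O)o1
F4 | step 10 | 6-{3-[(6-methoxy-1-oxo-3-pentyl-1H-isochromen-8-yl)oxy]-2-oxopropyl}-2,2-dimethyl-4H-1,3-dioxin-4-one | CC1(C)OC(=O)C=C(CC(=O)COc2cc(OC)cc3cc(CCCCC)oc(=O)c23)O1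
F5 | step 11 | 7-hydroxy-6-[(6-methoxy-1-oxo-3-pentyl-1H-isochromen-8-yl)oxy]-2,2-dimethyl-5-[(2-pentyl-1,3-dioxolan-2-yl)methyl]-4H-1,3-benzodioxin-4-one | CCCCCC1(Cc2c(Oc3cc(OC)cc4cc(CCCCC)oc(=O)c34)c(O)cc5OC(C)(C)OC(=O)c25)OCCO1
F6 | step 8 | 2-(2-pentyl-1,3-dioxolan-2-yl)acetaldehyde | CCCCCC1(CC=O)OCCO1
F7 | step 8 | 6-[4-hydroxy-2-oxo-5-(2-pentyl-1,3-dioxolan-2-yl)pentyl]-2,2-dimethyl-4H-1,3-dioxin-4-one | CC1(C)OC(=O)C=C(CC(=O)CC(O)CC2(CCCCC)OCCO2)O1
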